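**Plan**

Numbering: decalin C1–C10 (C4 gem-dimethyl, C5 ring-fusion CH, C8 CHMe, C9 quaternary), chain C11–C16 from C9 with C13 carrying the CH2O group, lactam atoms primed.
Cuts, in order: O–SO3H; C16–C3' (B-alkyl Suzuki–Miyaura); C13–C14 (auxiliary-controlled allylation); C12=C13 (cross-metathesis, then hydrogenation); C1=C10 (ring A, McMurry); C9–C11 (enolate allylation); C4–C3 (conjugate addition); C9–CH3.
Forward: ring B is (R)-pulegone; C9 is methylated, the C1–C3 arm is added at C4, C9 is allylated, ring A is closed by reductive carbonyl coupling, the chain is grown from the C9 allyl group, the preformed bromolactam is joined, and sulfation ends the route.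
Enabling feature: the trisubstituted C1=C10 alkene shared by rings A and B is the deoxygenated form of a ring B ketone (C10) and an aldehyde (C1) at the end of the C5–C4–C3–C2–C1 arm; the pulegone carbonyl becomes C10 and its isopropylidene carbon becomes C4.
Stereochemistry: C8 comes from pulegone; C5 and the C9 methyl are set by base equilibration to the all-equatorial ketone; quaternary C9 by axial allylation anti to the C5 side chain; C13 by the (R)-4-benzyloxazolidinone.

Key step: step 5

Assumption: the target is drawn as the free hydrogen sulfate, so the sulfate salt from the last step is protonated on an acidic ion-exchange resin and handled cold in solution.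

**Route**

Step 1
Reactants: 1 (R)-(+)-pulegone
Product: 2 (3R)-2,3-dimethyl-6-(propan-2-ylidene)cyclohexan-1-one (mixture of C2 epimers)
Conditions: LiN(iPr)2, THF, −78 °C; MeI, −78 → 0 °C
Reagents that add atoms: iodomethane, CI
Why: Kinetic deprotonation of the s-cis enone at the α'-methylene (C9) gives the cross-conjugated lithium enolate, whose SN2 methylation (enolate alkylation) installs the C9 methyl; the new C9 centre forms as an epimer mixture that is left unresolved because step 2 equilibrates it.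

Step 2
Reactants: 2 (3R)-2,3-dimethyl-6-(propan-2-ylidene)cyclohexan-1-one; 3 2-(2-bromoethyl)-1,3-dioxolane
Product: 6 (2S,3R,6S)-6-[4-(1,3-dioxolan-2-yl)-2-methylbutan-2-yl]-2,3-dimethylcyclohexan-1-one, via Grignard reagent 4 (not isolated), via silyl enol ether 5 (not isolated)
Conditions: 3, Mg, THF, 25–30 °C; then 2, CuBr·SMe2 (20 mol%), Me3SiCl, THF, −78 → −20 °C; then NaOMe, MeOH, 25 °C
Reagents that add atoms: none
Why: Copper-catalysed, Me3SiCl-accelerated conjugate addition of the Grignard reagent to the β,β-disubstituted enone creates the quaternary gem-dimethyl carbon C4, and NaOMe then cleaves the silyl enol ether and epimerises both α-carbons, so that C5 and C9 should settle under thermodynamic control in the chair with the C5 side chain, the C8 methyl and the C9 methyl all equatorial (side chain and C9 methyl each trans to the C8 methyl, as in menthone-type equilibria); minor epimers are to be separated and re-equilibrated.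

Step 3
Reactants: 6 (2S,3R,6S)-6-[4-(1,3-dioxolan-2-yl)-2-methylbutan-2-yl]-2,3-dimethylcyclohexan-1-one; 7 allyl bromide
Product: 8 (2R,3R,6S)-6-[4-(1,3-dioxolan-2-yl)-2-methylbutan-2-yl]-2,3-dimethyl-2-(prop-2-en-1-yl)cyclohexan-1-one
Conditions: LiN(iPr)2, THF, −78 → 0 °C; then 7, DMPU, −78 → 0 °C
Reagents that add atoms: none
Why: Enolate alkylation at C9, the only accessible α-CH (C5–H is shielded by the adjacent quaternary C4 and its enolate would eclipse the tertiary alkyl group with OLi); the quaternary centre is set by axial attack of allyl bromide on the half-chair that keeps the C5 side chain pseudoequatorial, that is on the face anti to that side chain, which places the allyl group cis to the C8 methyl and leaves the C9 methyl trans to it.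

Step 4
Reactants: 8 (2R,3R,6S)-6-[4-(1,3-dioxolan-2-yl)-2-methylbutan-2-yl]-2,3-dimethyl-2-(prop-2-en-1-yl)cyclohexan-1-one
Product: 9 4-[(1S,3R,4R)-3,4-dimethyl-2-oxo-3-(prop-2-en-1-yl)cyclohexyl]-4-methylpentanal
Conditions: 1 M HCl, THF, 25 °C
Reagents that add atoms: water, O
Why: Acid-catalysed acetal hydrolysis frees the C1 aldehyde under conditions too mild to enolise the hindered C10 ketone, so C5 is not epimerised and no aldol closure is expected; the keto aldehyde is used at once.

Step 5
Reactants: 9 4-[(1S,3R,4R)-3,4-dimethyl-2-oxo-3-(prop-2-en-1-yl)cyclohexyl]-4-methylpentanal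
Product: 10 (1R,2R,4aS)-1,2,5,5-tetramethyl-1-(prop-2-en-1-yl)-1,2,3,4,4a,5,6,7-octahydronaphthalene
Conditions: TiCl3(DME)1.5, Zn–Cu couple, DME, reflux; 9 added by syringe pump over ca. 30 h (high dilution)
Reagents that add atoms: none
Why: Intramolecular McMurry coupling: low-valent titanium made from TiCl3(DME)1.5 and Zn–Cu couple transfers one electron to each carbonyl, the ketyl carbons C1 and C10 combine on titanium to a cyclic 1,2-diolate (pinacolate), and at reflux both C–O bonds are cleaved to release the C1=C10 alkene. The closest known reaction type is the titanium-induced cyclisation of keto aldehydes to cycloalkenes. Ring A closes as a six-membered carbocycle by direct union of the two carbonyl carbons of a 1,6-dicarbonyl compound, so both ring-closing atoms end as the alkene and its position between C1 and C10 is fixed. No stereocentre is created; C5, C8 and C9 are spectators, and because no C10 carbocation is involved the C9 methyl cannot migrate. The selectivity needed is intramolecular coupling over intermolecular pinacol formation and over simple reduction of the aldehyde, which slow addition into excess reagent and the favourable six-membered closure should secure; the isolated allyl alkene is inert to the reagent.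

Step 6
Reactants: 11 (R)-4-benzyl-1,3-oxazolidin-2-one
Product: 12 (R)-3-acryloyl-4-benzyl-1,3-oxazolidin-2-one
Conditions: MeMgBr, THF, 0 °C; acryloyl chloride, −78 → 0 °C
Reagents that add atoms: acryloyl chloride, C=CC(=O)Cl
Why: N-Acylation of the bromomagnesium salt of the oxazolidinone (imide formation), the magnesium salt being chosen because it does not trigger anionic polymerisation of the acrylimide; the stereocentre of 11 is untouched.

Step 7
Reactants: 10 (1R,2R,4aS)-1,2,5,5-tetramethyl-1-(prop-2-en-1-yl)-1,2,3,4,4a,5,6,7-octahydronaphthalene; 12 (R)-3-acryloyl-4-benzyl-1,3-oxazolidin-2-one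
Product: 13 (R)-4-benzyl-3-{(E)-4-[(1R,2R,4aS)-1,2,5,5-tetramethyl-1,2,3,4,4a,5,6,7-octahydronaphthalen-1-yl]but-2-enoyl}-1,3-oxazolidin-2-one
Conditions: second-generation Hoveyda–Grubbs catalyst [RuCl2(H2IMes)(=CH-C6H4-2-OiPr)] (5 mol%), 12 (3 equiv), CH2Cl2, 40 °C
Reagents that add atoms: none
Why: Olefin cross-metathesis between the monosubstituted allyl alkene and the electron-poor acrylimide, partners that homodimerise at very different rates, should give the (E)-enoyl imide, while the trisubstituted C1=C10 alkene flanked by quaternary C9 is too hindered to enter the catalytic cycle.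

Step 8
Reactants: 13 (R)-4-benzyl-3-{(E)-4-[(1R,2R,4aS)-1,2,5,5-tetramethyl-1,2,3,4,4a,5,6,7-octahydronaphthalen-1-yl]but-2-enoyl}-1,3-oxazolidin-2-one
Product: 14 (R)-4-benzyl-3-{4-[(1R,2R,4aS)-1,2,5,5-tetramethyl-1,2,3,4,4a,5,6,7-octahydronaphthalen-1-yl]butanoyl}-1,3-oxazolidin-2-one
Conditions: H2 (1 atm), RhCl(PPh3)3 (10 mol%), toluene–EtOH, 25 °C
Reagents that add atoms: none
Why: Homogeneous hydrogenation with RhCl(PPh3)3, whose rate falls steeply with alkene substitution, should saturate the disubstituted C12=C13 bond and leave the trisubstituted ring alkene untouched and unisomerised.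

Step 9
Reactants: 14 (R)-4-benzyl-3-{4-[(1R,2R,4aS)-1,2,5,5-tetramethyl-1,2,3,4,4a,5,6,7-octahydronaphthalen-1-yl]butanoyl}-1,3-oxazolidin-2-one; 7 allyl bromide
Product: 15 (R)-4-benzyl-3-[(2S)-2-{2-[(1R,2R,4aS)-1,2,5,5-tetramethyl-1,2,3,4,4a,5,6,7-octahydronaphthalen-1-yl]ethyl}pent-4-enoyl]-1,3-oxazolidin-2-one
Conditions: NaN(SiMe3)2, THF, −78 °C; then 7, −78 → −45 °C
Reagents that add atoms: none
Why: Evans asymmetric alkylation, in which the chelated (Z)-sodium enolate is attacked by allyl bromide on the face opposite the benzyl group of the (R)-auxiliary; this sets C13 as (2S) in 15, the arrangement that is named (R) in the target once the allyl group has become the saturated chain.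

Step 10
Reactants: 15 (R)-4-benzyl-3-[(2S)-2-{2-[(1R,2R,4aS)-1,2,5,5-tetramethyl-1,2,3,4,4a,5,6,7-octahydronaphthalen-1-yl]ethyl}pent-4-enoyl]-1,3-oxazolidin-2-one
Product: 16 (2S)-2-{2-[(1R,2R,4aS)-1,2,5,5-tetramethyl-1,2,3,4,4a,5,6,7-octahydronaphthalen-1-yl]ethyl}pent-4-en-1-ol
Conditions: LiBH4, MeOH (1 equiv), Et2O, 0 °C
Reagents that add atoms: none
Why: Hydride reduction of the imide (reductive auxiliary cleavage) turns the acyl carbon into the CH2OH that will carry the sulfate and releases the oxazolidinone without touching C13 or either alkene.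

Step 11
Reactants: 17 3-methylbutan-1-amine; 18 2,5-dimethoxy-2,5-dihydrofuran
Product: 19 1-(3-methylbutyl)-1,5-dihydro-2H-pyrrol-2-one
Conditions: 1 M HCl (aq), 25 °C; then NaHCO3
Reagents that add atoms: none
Why: Acid hydrolysis of the bis-acetal liberates (Z)-but-2-enedial, which condenses with the primary amine to a cyclic hemiaminal that loses water and tautomerises to the conjugated γ-lactam (one-pot amine–dialdehyde lactam condensation).

Step 12
Reactants: 19 1-(3-methylbutyl)-1,5-dihydro-2H-pyrrol-2-one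
Product: 21 3-bromo-1-(3-methylbutyl)-1,5-dihydro-2H-pyrrol-2-one, via trans-dibromide 20 (not isolated)
Conditions: Br2, CH2Cl2, 0 °C; then Et3N, 0 → 25 °C
Reagents that add atoms: bromine, BrBr
Why: Bromine addition to the lactam alkene followed by amine-induced E1cB loss of HBr (removal of the acidic C3'–H, departure of the C4' bromide) is the standard addition–elimination α-bromination of an α,β-unsaturated carbonyl compound.

Step 13
Reactants: 16 (2S)-2-{2-[(1R,2R,4aS)-1,2,5,5-tetramethyl-1,2,3,4,4a,5,6,7-octahydronaphthalen-1-yl]ethyl}pent-4-en-1-ol; 21 3-bromo-1-(3-methylbutyl)-1,5-dihydro-2H-pyrrol-2-one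
Product: 23 3-[(4R)-4-(hydroxymethyl)-6-[(1R,2R,4aS)-1,2,5,5-tetramethyl-1,2,3,4,4a,5,6,7-octahydronaphthalen-1-yl]hexyl]-1-(3-methylbutyl)-1,5-dihydro-2H-pyrrol-2-one, via bis-boryl intermediate 22 (not isolated)
Conditions: 9-BBN dimer (2.5 equiv B–H), THF, 0 → 25 °C; then 21, PdCl2(dppf) (5 mol%), AsPh3, Cs2CO3, DMF–H2O, 25 °C
Reagents that add atoms: none
Why: Anti-Markovnikov hydroboration of the terminal alkene by 9-BBN (the extra equivalent masks the hydroxyl in the flask as its borinate, and the hindered ring alkene is inert) followed by B-alkyl Suzuki–Miyaura coupling with the α-bromo unsaturated lactam, a coupling established for α-halo enones, forms the C16–C3' bond; the aqueous base hydrolyses the O–B bond.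

Step 14
Reactants: 23 3-[(4R)-4-(hydroxymethyl)-6-[(1R,2R,4aS)-1,2,5,5-tetramethyl-1,2,3,4,4a,5,6,7-octahydronaphthalen-1-yl]hexyl]-1-(3-methylbutyl)-1,5-dihydro-2H-pyrrol-2-one
Product: 25 [(2R)-2-{2-[(1R,2R,4aS)-1,2,5,5-tetramethyl-1,2,3,4,4a,5,6,7-octahydronaphthalen-1-yl]ethyl}-5-[1-(3-methylbutyl)-2-oxo-2,5-dihydro-1H-pyrrol-3-yl]pentyl] hydrogen sulfate, via pyridinium sulfate 24 (not isolated)
Conditions: SO3·pyridine, pyridine, 25 °C; then acidic ion-exchange resin (H+ form), MeOH–H2O, 0 °C
Reagents that add atoms: sulfur trioxide–pyridine complex, [O-]S(=O)(=O)[n+]1ccccc1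
Why: O-Sulfation of the primary alcohol with the SO3·pyridine complex (sulfate monoester formation), to which the tertiary lactam and both alkenes are inert, followed by cation exchange to the free hydrogen sulfate.

**Compound list**

1 | (R)-(+)-pulegone, (5R)-5-methyl-2-(propan-2-ylidene)cyclohexan-1-one | C[C@@H]1CCC(=C(C)C)C(=O)C1 | starting material
2 | (3R)-2,3-dimethyl-6-(propan-2-ylidene)cyclohexan-1-one, mixture of C2 epimers | C[C@@H]1CCC(=C(C)C)C(=O)C1C | intermediate
3 | 2-(2-bromoethyl)-1,3-dioxolane | BrCCC1OCCO1 | starting material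
4 | [2-(1,3-dioxolan-2-yl)ethyl]magnesium bromide | Br[Mg]CCC1OCCO1 | intermediate
5 | ({(5R)-2-[4-(1,3-dioxolan-2-yl)-2-methylbutan-2-yl]-5,6-dimethylcyclohex-1-en-1-yl}oxy)trimethylsilane, mixture of C6 epimers | C[C@@H]1CCC(C(C)(C)CCC2OCCO2)=C(O[Si](C)(C)C)C1C | intermediate
6 | (2S,3R,6S)-6-[4-(1,3-dioxolan-2-yl)-2-methylbutan-2-yl]-2,3-dimethylcyclohexan-1-one (all-equatorial) | C[C@@H]1CC[C@@H](C(C)(C)CCC2OCCO2)C(=O)[C@H]1C | intermediate
7 | allyl bromide, 3-bromoprop-1-ene | C=CCBr | starting material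
8 | (2R,3R,6S)-6-[4-(1,3-dioxolan-2-yl)-2-methylbutan-2-yl]-2,3-dimethyl-2-(prop-2-en-1-yl)cyclohexan-1-one | C=CC[C@@]1(C)C(=O)[C@H](C(C)(C)CCC2OCCO2)CC[C@H]1C | intermediate
9 | 4-[(1S,3R,4R)-3,4-dimethyl-2-oxo-3-(prop-2-en-1-yl)cyclohexyl]-4-methylpentanal | C=CC[C@@]1(C)C(=O)[C@H](C(C)(C)CCC=O)CC[C@H]1C | intermediate
10 | (1R,2R,4aS)-1,2,5,5-tetramethyl-1-(prop-2-en-1-yl)-1,2,3,4,4a,5,6,7-octahydronaphthalene | C=CC[C@@]1(C)C2=CCCC(C)(C)[C@@H]2CC[C@H]1C | intermediate
11 | (R)-4-benzyl-1,3-oxazolidin-2-one | O=C1N[C@H](Cc2ccccc2)CO1 | starting material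
12 | (R)-3-acryloyl-4-benzyl-1,3-oxazolidin-2-one | C=CC(=O)N1[C@H](Cc2ccccc2)COC1=O | intermediate
13 | (R)-4-benzyl-3-{(E)-4-[(1R,2R,4aS)-1,2,5,5-tetramethyl-1,2,3,4,4a,5,6,7-octahydronaphthalen-1-yl]but-2-enoyl}-1,3-oxazolidin-2-one | O=C(/C=C/C[C@@]1(C)C2=CCCC(C)(C)[C@@H]2CC[C@H]1C)N3[C@H](Cc4ccccc4)COC3=O | intermediate
14 | (R)-4-benzyl-3-{4-[(1R,2R,4aS)-1,2,5,5-tetramethyl-1,2,3,4,4a,5,6,7-octahydronaphthalen-1-yl]butanoyl}-1,3-oxazolidin-2-one | O=C(CCC[C@@]1(C)C2=CCCC(C)(C)[C@@H]2CC[C@H]1C)N3[C@H](Cc4ccccc4)COC3=O | intermediate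
15 | (R)-4-benzyl-3-[(2S)-2-{2-[(1R,2R,4aS)-1,2,5,5-tetramethyl-1,2,3,4,4a,5,6,7-octahydronaphthalen-1-yl]ethyl}pent-4-enoyl]-1,3-oxazolidin-2-one | C=CC[C@H](CC[C@@]1(C)C2=CCCC(C)(C)[C@@H]2CC[C@H]1C)C(=O)N3[C@H](Cc4ccccc4)COC3=O | intermediate
16 | (2S)-2-{2-[(1R,2R,4aS)-1,2,5,5-tetramethyl-1,2,3,4,4a,5,6,7-octahydronaphthalen-1-yl]ethyl}pent-4-en-1-ol | C=CC[C@H](CC[C@@]1(C)C2=CCCC(C)(C)[C@@H]2CC[C@H]1C)CO | intermediate
17 | 3-methylbutan-1-amine | CC(C)CCN | starting material
18 | 2,5-dimethoxy-2,5-dihydrofuran (cis/trans mixture) | COC1C=CC(OC)O1 | starting material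
19 | 1-(3-methylbutyl)-1,5-dihydro-2H-pyrrol-2-one | CC(C)CCN1CC=CC1=O | intermediate
20 | trans-3,4-dibromo-1-(3-methylbutyl)pyrrolidin-2-one (racemic, one enantiomer drawn) | CC(C)CCN1C[C@H](Br)[C@@H](Br)C1=O | intermediate
21 | 3-bromo-1-(3-methylbutyl)-1,5-dihydro-2H-pyrrol-2-one | CC(C)CCN1CC=C(Br)C1=O | intermediate
22 | bis-boryl intermediate: 16 with C16 bonded to a 9-borabicyclo[3.3.1]nonan-9-yl group and the hydroxyl as its 9-borabicyclo[3.3.1]nonan-9-yl borinate | O(B1C2CCCC1CCC2)C[C@H](CCCB3C4CCCC3CCC4)CC[C@@]5(C)C6=CCCC(C)(C)[C@@H]6CC[C@H]5C | intermediate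
23 | 3-[(4R)-4-(hydroxymethyl)-6-[(1R,2R,4aS)-1,2,5,5-tetramethyl-1,2,3,4,4a,5,6,7-octahydronaphthalen-1-yl]hexyl]-1-(3-methylbutyl)-1,5-dihydro-2H-pyrrol-2-one | CC(C)CCN1CC=C(CCC[C@H](CC[C@@]2(C)C3=CCCC(C)(C)[C@@H]3CC[C@H]2C)CO)C1=O | intermediate
24 | pyridinium salt of the alkyl sulfate 25 | CC(C)CCN1CC=C(CCC[C@H](CC[C@@]2(C)C3=CCCC(C)(C)[C@@H]3CC[C@H]2C)COS(=O)(=O)[O-])C1=O.c1cc[nH+]cc1 | intermediate
25 | [(2R)-2-{2-[(1R,2R,4aS)-1,2,5,5-tetramethyl-1,2,3,4,4a,5,6,7-octahydronaphthalen-1-yl]ethyl}-5-[1-(3-methylbutyl)-2-oxo-2,5-dihydro-1H-pyrrol-3-yl]pentyl] hydrogen sulfate (CNP0218721.1) | CC(C)CCN1CC=C(CCC[C@H](CC[C@@]2(C)C3=CCCC(C)(C)[C@@H]3CC[C@H]2C)COS(=O)(=O)O)C1=O | target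

**Count and risks**

Total steps: 14. Longest linear sequence: 11 steps (steps 1–5, 7–10, 13 and 14, from (R)-pulegone).

Steps most likely to fail:

Step 5. The congested titanium pinacolate at C10 may fail to deoxygenate, or the aldehyde may couple between molecules or be reduced before the ring closes. The fallback sets out from 9 and keeps the C1–C10 union but splits it into two stages. SmI2 in THF with t-BuOH at −78 °C should carry out the ketyl–carbonyl pinacol cyclisation and stop at the cis-8,8a-diol F1 (both carbinol configurations are erased later). 1,1'-Thiocarbonyldiimidazole with DMAP in hot toluene converts it into the cyclic thionocarbonate F2. Corey–Winter olefination with P(OMe)3 at reflux then extrudes the alkene by syn elimination, again without a C10 cation, and the route is rejoined at 10.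

Step 3. The allyl bromide may attack the wrong face of the C9 enolate, because the adjacent C8 methyl and the C5 side chain pull the half-chair in opposite directions. The fallback sets out from 6 and replaces substrate control by ligand control. The same lithium enolate is trapped on oxygen with allyl chloroformate (TMEDA, THF, −78 °C) to give the allyl enol carbonate F3. Decarboxylative Tsuji allylation with Pd2(dba)3 and a chiral t-BuPHOX ligand in THF at 25 °C forms the C9–C11 bond inside the chiral palladium–allyl enolate complex; the (S)-ligand is expected to be the matching enantiomer. The route is rejoined at 8.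

Step 13. The free hydroxyl consumes borane, and the resulting borinate may slow transmetalation enough for protodebromination or base-induced decomposition of 21 to win. The fallback sets out from 16 and removes the O–B chemistry by a protecting-group detour. TBSCl and imidazole in DMF give the TBS ether F4. One equivalent of 9-BBN gives the B-alkyl borane F5. Coupling with 21 under the same palladium conditions gives the silylated coupling product F6, and Bu4NF in THF releases the alcohol, rejoining the route at 23.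

Further compounds
F1 | step 5 | (1R,2R,4aS)-1,2,5,5-tetramethyl-1-(prop-2-en-1-yl)decahydronaphthalene-8,8a-diol, 8,8a-cis, carbinol configurations left open | C=CC[C@@]1(C)C2(O)C(O)CCC(C)(C)[C@@H]2CC[C@H]1C
F2 | step 5 | cyclic thionocarbonate (1,3-dioxolane-2-thione) of diol F1 | C=CC[C@@]1(C)C23OC(=S)OC2CCC(C)(C)[C@@H]3CC[C@H]1C
F3 | step 3 | allyl {(3R,6S)-6-[4-(1,3-dioxolan-2-yl)-2-methylbutan-2-yl]-2,3-dimethylcyclohex-1-en-1-yl} carbonate | C=CCOC(=O)OC1=C(C)[C@H](C)CC[C@H]1C(C)(C)CCC2OCCO2
F4 | step 13 | tert-butyldimethyl{[(2S)-2-{2-[(1R,2R,4aS)-1,2,5,5-tetramethyl-1,2,3,4,4a,5,6,7-octahydronaphthalen-1-yl]ethyl}pent-4-en-1-yl]oxy}silane | C=CC[C@H](CC[C@@]1(C)C2=CCCC(C)(C)[C@@H]2CC[C@H]1C)CO[Si](C)(C)C(C)(C)C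
F5 | step 13 | 9-[(4R)-4-{[(tert-butyldimethylsilyl)oxy]methyl}-6-[(1R,2R,4aS)-1,2,5,5-tetramethyl-1,2,3,4,4a,5,6,7-octahydronaphthalen-1-yl]hexyl]-9-borabicyclo[3.3.1]nonane | CC(C)(C)[Si](C)(C)OC[C@H](CCCB1C2CCCC1CCC2)CC[C@@]3(C)C4=CCCC(C)(C)[C@@H]4CC[C@H]3C
F6 | step 13 | 3-[(4R)-4-{[(tert-butyldimethylsilyl)oxy]methyl}-6-[(1R,2R,4aS)-1,2,5,5-tetramethyl-1,2,3,4,4a,5,6,7-octahydronaphthalen-1-yl]hexyl]-1-(3-methylbutyl)-1,5-dihydro-2H-pyrrol-2-one | CC(C)CCN1CC=C(CCC[C@H](CC[C@@]2(C)C3=CCCC(C)(C)[C@@H]3CC[C@H]2C)CO[Si](C)(C)C(C)(C)C)C1=O
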